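**Strategy.** The oxepanone ring of the ketone half (O1, C2 = CMe2, C3 = C=O, C4, C5, C6 = quaternary C–Me, C7 = O–CH) is read as an aldehyde C7=O1 inserted between an electrophilic C2 and a nucleophilic C6. In the key step one catalyst makes pent-4-enal react with an epoxy (Z)-allylsilane from nerol: epoxide-opening acetalisation forges O1–C2, and silyl-Prins ring expansion of the resulting dioxolane forges C6–C7, setting both stereocentres. The oxepane formed serves both halves: an aldol reaction closes the acetoxy-bearing cyclohexane, an enolate alkenylation the methylidene cyclohexane, and an alkylchromium addition joins them.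

Key step: step 4

Remark: in the text each half is numbered O1, C2 (CMe2), C3, C4, C5, C6 (C–Me), C7 (O–CH), then C8, C9, C10, C11 round the cyclohexane (C11 bonded to C6); C12 and C13 are the linker carbons; primed locants belong to the hydroxy half. Compound names use systematic locants.
Remark: nerol and pent-4-enal are taken as commercial; the ketone catalyst of step 2 is the enantiomer of the common D-fructose-derived Shi ketone.
Remark: the carbinol centre made in step 15 is carried as a mixture of epimers because step 17 removes it.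

Step 1
Reactants: 1 nerol
Product: 2 (2Z)-3,7-dimethylocta-2,6-dien-1-yl methyl carbonate
Conditions: ClCO2Me, pyridine, CH2Cl2, 0 °C
Reagents that add atoms: methyl chloroformate, COC(=O)Cl
Why: Carbonate formation by acylation of the primary allylic alcohol should leave both alkenes untouched; the carbonate is the later leaving group for palladium and deactivates the proximal alkene towards epoxidation.

Step 2
Reactants: 2 (2Z)-3,7-dimethylocta-2,6-dien-1-yl methyl carbonate
Product: 3 methyl (2Z)-5-[(2S)-3,3-dimethyloxiran-2-yl]-3-methylpent-2-en-1-yl carbonate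
Conditions: 1,2:4,5-di-O-isopropylidene-β-L-erythro-hexo-2,3-diulo-2,6-pyranose (30 mol %), Oxone (2 KHSO5·KHSO4·K2SO4), K2CO3, Bu4NHSO4, MeCN/CH2(OMe)2, aq. Na2B4O7 buffer (pH 10.5), 0 °C
Reagents that add atoms: potassium peroxymonosulfate, [K+].[O-]S(=O)(=O)OO
Why: Shi asymmetric epoxidation should oxidise only the electron-rich distal trisubstituted alkene (the proximal one is deactivated by the allylic carbonate), and the L-fructose-derived dioxirane should deliver oxygen through the spiro transition state to the face that gives the (S)-epoxide, the future C3 stereocentre.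

Step 3
Reactants: 3 methyl (2Z)-5-[(2S)-3,3-dimethyloxiran-2-yl]-3-methylpent-2-en-1-yl carbonate
Product: 4 {(2Z)-5-[(2S)-3,3-dimethyloxiran-2-yl]-3-methylpent-2-en-1-yl}trimethylsilane
Conditions: Pd2(dba)3 (tris(dibenzylideneacetone)dipalladium, 2.5 mol %), Me3SiSiMe3, DMF, 60 °C
Reagents that add atoms: hexamethyldisilane, C[Si](C)(C)[Si](C)(C)C
Why: Palladium-catalysed allylic silylation of an allylic carbonate with a disilane should give the linear allylsilane by C–Si bond formation at the less hindered terminus of the π-allyl complex; the Z geometry is kept because isomerisation would have to pass through the tertiary σ-allyl species, and the isolated epoxide is inert to zerovalent palladium.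

Step 4
Reactants: 4 {(2Z)-5-[(2S)-3,3-dimethyloxiran-2-yl]-3-methylpent-2-en-1-yl}trimethylsilane, 5 pent-4-enal
Product: 8 (3S,6S,7S)-7-(but-3-en-1-yl)-6-ethenyl-2,2,6-trimethyloxepan-3-ol, via dioxolane acetal 6 (not isolated), via trimethylsilyl ether 7 (not isolated)
Conditions: 5 (3 equiv), Me3SiOTf (0.3 equiv), 2,6-di-tert-butyl-4-methylpyridine (0.1 equiv), CH2Cl2, −78 to −30 °C; then K2CO3, MeOH, 0 °C
Reagents that add atoms: none
Why: Proposed new method: Me3SiOTf should open the trisubstituted epoxide at its tertiary carbon with the aldehyde oxygen (new O1–C2 bond, as in the known Lewis-acid acetalisation of epoxides) to give dioxolane 6, and the same catalyst should then re-ionise 6 at the less hindered secondary oxygen so that the oxocarbenium ion is captured by the γ-carbon of the allylsilane (new C6–C7 bond, Me3Si+ passing to triflate and ending on the C3 oxygen in 7); the closest known reactions are silyl-Prins and acetal–allylsilane cyclisations to oxepanes. The oxepane closes in a 7-exo-trig mode onto the allylsilane π bond through a chair-like transition state with the CMe2 carbon on the twist axis. C7 is set by the (E)-oxocarbenium ion, which keeps the butenyl chain pseudo-equatorial. C6 is set by the (Z)-allylsilane, whose CH2SiMe3 group forces the vinyl group pseudo-equatorial and the methyl group pseudo-axial (allylic strain). Both centres are set relative to C3 because the incoming carbon displaces the departing C3 oxygen from the opposite face, which holds that oxygen pseudo-axial. The step needs seven-membered closure through the tertiary oxygen to beat six-membered closure through the secondary oxygen, which is secured because the less hindered secondary oxygen is the one silylated and expelled; excess aldehyde at −78 °C should suppress direct attack of the allylsilane on the activated epoxide.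

Step 5
Reactants: 8 (3S,6S,7S)-7-(but-3-en-1-yl)-6-ethenyl-2,2,6-trimethyloxepan-3-ol
Product: 9 4-[(2S,3S,6S)-3-ethenyl-6-hydroxy-3,7,7-trimethyloxepan-2-yl]butan-2-one
Conditions: PdCl2 (10 mol %), CuCl (20 mol %), O2 (1 atm), DMF/H2O 7:1, rt
Reagents that add atoms: water, O
Why: Tsuji–Wacker oxidation should convert the unhindered terminal alkene into the methyl ketone by Markovnikov hydroxypalladation, while the vinyl group on the quaternary carbon is too hindered to react at a comparable rate.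

Step 6
Reactants: 9 4-[(2S,3S,6S)-3-ethenyl-6-hydroxy-3,7,7-trimethyloxepan-2-yl]butan-2-one
Product: 10 2-[(2S,3S,6S)-6-hydroxy-3,7,7-trimethyl-2-(3-oxobutyl)oxepan-3-yl]acetaldehyde
Conditions: PdCl2(PhCN)2 (12 mol %), CuCl2·2H2O (12 mol %), AgNO2 (6 mol %), O2 (1 atm), t-BuOH/MeNO2 15:1, rt
Reagents that add atoms: dioxygen, O=O
Why: Aldehyde-selective (anti-Markovnikov) Wacker oxidation under nitrite co-catalysis should oxidise the remaining vinyl group at its terminal carbon, which the adjacent quaternary centre favours, without touching ketone or alcohol.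

Step 7
Reactants: 10 2-[(2S,3S,6S)-6-hydroxy-3,7,7-trimethyl-2-(3-oxobutyl)oxepan-3-yl]acetaldehyde
Product: 11 (3S,5aS,6S,7R,9aS)-3,7-dihydroxy-2,2,5a,7-tetramethyldecahydro-1-benzoxepine-6-carbaldehyde
Conditions: (S)-proline (30 mol %), DMSO, rt
Reagents that add atoms: none
Why: Amine-catalysed intramolecular aldol addition (6-enolexo) of the aldehyde enamine to the methyl ketone should close the cyclohexane; the addition is reversible, so C10 and C11 should settle as the diastereomer with equatorial formyl and equatorial methyl (axial hydroxyl), which avoids a 1,3-diaxial methyl–methyl contact with the angular methyl group.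

Step 8
Reactants: 11 (3S,5aS,6S,7R,9aS)-3,7-dihydroxy-2,2,5a,7-tetramethyldecahydro-1-benzoxepine-6-carbaldehyde
Product: 12 (3S,5aS,6R,7R,9aS)-6-(hydroxymethyl)-2,2,5a,7-tetramethyldecahydro-1-benzoxepine-3,7-diol
Conditions: NaBH4, MeOH/CH2Cl2, −78 °C
Reagents that add atoms: none
Why: Borohydride reduction of the only carbonyl group should give the primary alcohol at low temperature before retro-aldol cleavage or epimerisation can occur.

Step 9
Reactants: 12 (3S,5aS,6R,7R,9aS)-6-(hydroxymethyl)-2,2,5a,7-tetramethyldecahydro-1-benzoxepine-3,7-diol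
Product: 13 (3S,5aS,6S,7R,9aS)-6-(iodomethyl)-2,2,5a,7-tetramethyldecahydro-1-benzoxepine-3,7-diol
Conditions: I2, PPh3, imidazole, CH2Cl2, 0 °C
Reagents that add atoms: iodine, II
Why: Appel-type iodination (Garegg–Samuelsson conditions) should convert only the primary hydroxyl, the neopentyl secondary and the tertiary hydroxyls being too hindered to form the alkoxyphosphonium salt.

Step 10
Reactants: 13 (3S,5aS,6S,7R,9aS)-6-(iodomethyl)-2,2,5a,7-tetramethyldecahydro-1-benzoxepine-3,7-diol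
Product: 14 (5aS,6S,7R,9aS)-7-hydroxy-6-(iodomethyl)-2,2,5a,7-tetramethyloctahydro-1-benzoxepin-3(2H)-one
Conditions: Dess–Martin periodinane, NaHCO3, CH2Cl2, rt
Reagents that add atoms: none
Why: Dess–Martin oxidation should convert the secondary alcohol into the C3 ketone, the tertiary alcohol and the primary iodide being inert.

Step 11
Reactants: 9 4-[(2S,3S,6S)-3-ethenyl-6-hydroxy-3,7,7-trimethyloxepan-2-yl]butan-2-one
Product: 15 4-[(2S,3S,6S)-6-{[tert-butyl(dimethyl)silyl]oxy}-3-ethenyl-3,7,7-trimethyloxepan-2-yl]butan-2-one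
Conditions: t-BuMe2SiOTf, 2,6-lutidine, CH2Cl2, −78 °C
Reagents that add atoms: tert-butyldimethylsilyl trifluoromethanesulfonate, CC(C)(C)[Si](C)(C)OS(=O)(=O)C(F)(F)F
Why: Silyl ether formation with the silyl triflate should protect the hindered secondary alcohol, 2,6-lutidine at −78 °C being too weak a base to turn the methyl ketone into its silyl enol ether.

Step 12
Reactants: 15 4-[(2S,3S,6S)-6-{[tert-butyl(dimethyl)silyl]oxy}-3-ethenyl-3,7,7-trimethyloxepan-2-yl]butan-2-one
Product: 16 4-[(2S,3S,6S)-6-{[tert-butyl(dimethyl)silyl]oxy}-3-ethenyl-3,7,7-trimethyloxepan-2-yl]but-1-en-2-yl trifluoromethanesulfonate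
Conditions: KN(SiMe3)2, THF, −78 °C; then PhNTf2, −78 to 0 °C
Reagents that add atoms: N-phenylbis(trifluoromethanesulfonimide), O=S(=O)(N(c1ccccc1)S(=O)(=O)C(F)(F)F)C(F)(F)F
Why: Enol triflate formation after kinetic deprotonation of the methyl ketone at its methyl group by the bulky amide should give the 2-triflyloxy-1-alkene.

Step 13
Reactants: 16 4-[(2S,3S,6S)-6-{[tert-butyl(dimethyl)silyl]oxy}-3-ethenyl-3,7,7-trimethyloxepan-2-yl]but-1-en-2-yl trifluoromethanesulfonate
Product: 17 4-[(2S,3S,6S)-6-{[tert-butyl(dimethyl)silyl]oxy}-3,7,7-trimethyl-3-(2-oxoethyl)oxepan-2-yl]but-1-en-2-yl trifluoromethanesulfonate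
Conditions: PdCl2(PhCN)2 (12 mol %), CuCl2·2H2O (12 mol %), AgNO2 (6 mol %), O2 (1 atm), t-BuOH/MeNO2 15:1, rt
Reagents that add atoms: dioxygen, O=O
Why: Aldehyde-selective Wacker oxidation should again oxidise the vinyl group on the quaternary carbon at its terminus, the electron-poor enol triflate alkene being unreactive towards divalent palladium.

Step 14
Reactants: 17 4-[(2S,3S,6S)-6-{[tert-butyl(dimethyl)silyl]oxy}-3,7,7-trimethyl-3-(2-oxoethyl)oxepan-2-yl]but-1-en-2-yl trifluoromethanesulfonate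
Product: 18 (3S,5aS,6R,9aS)-3-{[tert-butyl(dimethyl)silyl]oxy}-2,2,5a-trimethyl-7-methylidenedecahydro-1-benzoxepine-6-carbaldehyde
Conditions: Pd(OAc)2 (5 mol %), rac-2,2'-bis(diphenylphosphino)-1,1'-binaphthyl (7.5 mol %), Cs2CO3, THF, 60 °C
Reagents that add atoms: none
Why: Palladium-catalysed intramolecular α-alkenylation of the aldehyde enolate (oxidative addition of the alkenyl triflate, C–C reductive elimination) should close the cyclohexane and leave the exocyclic methylene group; the new α-centre C11' is epimerisable under the basic conditions and should settle with the formyl group equatorial.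

Step 15
Reactants: 14 (5aS,6S,7R,9aS)-7-hydroxy-6-(iodomethyl)-2,2,5a,7-tetramethyloctahydro-1-benzoxepin-3(2H)-one, 18 (3S,5aS,6R,9aS)-3-{[tert-butyl(dimethyl)silyl]oxy}-2,2,5a-trimethyl-7-methylidenedecahydro-1-benzoxepine-6-carbaldehyde
Product: 19 (5aS,6S,7R,9aS)-6-{2-[(3S,5aS,6R,9aS)-3-{[tert-butyl(dimethyl)silyl]oxy}-2,2,5a-trimethyl-7-methylidenedecahydro-1-benzoxepin-6-yl]-2-hydroxyethyl}-7-hydroxy-2,2,5a,7-tetramethyloctahydro-1-benzoxepin-3(2H)-one (both carbinol epimers)
Conditions: CrCl2 (4 equiv), Co(C32H16N8) (cobalt phthalocyanine, 5 mol %), DMF, rt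
Reagents that add atoms: none
Why: Takai alkylchromium addition: cobalt-catalysed reduction of the primary iodide by CrCl2 should give an alkylchromium species that adds to the aldehyde (C12–C13 bond) and tolerates the ketone and the free tertiary alcohol; the new carbinol centre is uncontrolled and is removed in step 17.

Step 16
Reactants: 19 (5aS,6S,7R,9aS)-6-{2-[(3S,5aS,6R,9aS)-3-{[tert-butyl(dimethyl)silyl]oxy}-2,2,5a-trimethyl-7-methylidenedecahydro-1-benzoxepin-6-yl]-2-hydroxyethyl}-7-hydroxy-2,2,5a,7-tetramethyloctahydro-1-benzoxepin-3(2H)-one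
Product: 20 O-{1-[(3S,5aS,6R,9aS)-3-{[tert-butyl(dimethyl)silyl]oxy}-2,2,5a-trimethyl-7-methylidenedecahydro-1-benzoxepin-6-yl]-2-[(5aS,6S,7R,9aS)-7-hydroxy-2,2,5a,7-tetramethyl-3-oxodecahydro-1-benzoxepin-6-yl]ethyl} O-phenyl carbonothioate (both epimers)
Conditions: PhOC(S)Cl, pyridine, 4-(dimethylamino)pyridine (cat.), CH2Cl2, rt
Reagents that add atoms: O-phenyl chlorothionoformate, S=C(Cl)Oc1ccccc1
Why: Thionocarbonate formation (first stage of the Barton–McCombie deoxygenation) should occur at the secondary alcohol only, the axial tertiary alcohol with its 1,3-diaxial methyl neighbour being too hindered.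

Step 17
Reactants: 20 O-{1-[(3S,5aS,6R,9aS)-3-{[tert-butyl(dimethyl)silyl]oxy}-2,2,5a-trimethyl-7-methylidenedecahydro-1-benzoxepin-6-yl]-2-[(5aS,6S,7R,9aS)-7-hydroxy-2,2,5a,7-tetramethyl-3-oxodecahydro-1-benzoxepin-6-yl]ethyl} O-phenyl carbonothioate
Product: 21 (5aS,6S,7R,9aS)-6-{2-[(3S,5aS,6R,9aS)-3-{[tert-butyl(dimethyl)silyl]oxy}-2,2,5a-trimethyl-7-methylidenedecahydro-1-benzoxepin-6-yl]ethyl}-7-hydroxy-2,2,5a,7-tetramethyloctahydro-1-benzoxepin-3(2H)-one
Conditions: Bu3SnH (high concentration), PhSeSePh (10 mol %), 2,2'-azobis(2-methylpropionitrile) (cat.), benzene, 80 °C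
Reagents that add atoms: none
Why: Barton–McCombie radical deoxygenation should remove the C13 oxygen; benzeneselenol formed in situ transfers hydrogen fast enough to outrun 1,2-vinyl migration of the homoallylic radical (polarity-reversal catalysis).

Step 18
Reactants: 21 (5aS,6S,7R,9aS)-6-{2-[(3S,5aS,6R,9aS)-3-{[tert-butyl(dimethyl)silyl]oxy}-2,2,5a-trimethyl-7-methylidenedecahydro-1-benzoxepin-6-yl]ethyl}-7-hydroxy-2,2,5a,7-tetramethyloctahydro-1-benzoxepin-3(2H)-one
Product: 22 (5aS,6S,7R,9aS)-6-{2-[(3S,5aS,6R,9aS)-3-{[tert-butyl(dimethyl)silyl]oxy}-2,2,5a-trimethyl-7-methylidenedecahydro-1-benzoxepin-6-yl]ethyl}-2,2,5a,7-tetramethyl-3-oxodecahydro-1-benzoxepin-7-yl acetate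
Conditions: Ac2O (excess), 4-(dimethylamino)pyridine, Et3N, CH2Cl2, 40 °C
Reagents that add atoms: acetic anhydride, CC(=O)OC(C)=O
Why: Nucleophile-catalysed acetylation with excess anhydride should esterify the hindered tertiary alcohol; the ketone, flanked by a quaternary carbon, should not form an enol acetate.

Step 19
Reactants: 22 (5aS,6S,7R,9aS)-6-{2-[(3S,5aS,6R,9aS)-3-{[tert-butyl(dimethyl)silyl]oxy}-2,2,5a-trimethyl-7-methylidenedecahydro-1-benzoxepin-6-yl]ethyl}-2,2,5a,7-tetramethyl-3-oxodecahydro-1-benzoxepin-7-yl acetate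
Product: 23 (5aS,6S,7R,9aS)-6-{2-[(3S,5aS,6R,9aS)-3-hydroxy-2,2,5a-trimethyl-7-methylidenedecahydro-1-benzoxepin-6-yl]ethyl}-2,2,5a,7-tetramethyl-3-oxodecahydro-1-benzoxepin-7-yl acetate (CNP0148623.1)
Conditions: HF·pyridine, pyridine/THF, 0 °C to rt
Reagents that add atoms: none
Why: Fluoride-mediated silyl ether cleavage under buffered, non-basic conditions should free the C3' alcohol and leave the tertiary acetate, the ketone and the exocyclic alkene untouched.

**Compound list**

1 | nerol, (2Z)-3,7-dimethylocta-2,6-dien-1-ol | CC(C)=CCC/C(C)=C\CO | starting material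
2 | (2Z)-3,7-dimethylocta-2,6-dien-1-yl methyl carbonate | CC(C)=CCC/C(C)=C\COC(=O)OC | intermediate
3 | methyl (2Z)-5-[(2S)-3,3-dimethyloxiran-2-yl]-3-methylpent-2-en-1-yl carbonate | CC1(C)O[C@H]1CC/C(C)=C\COC(=O)OC | intermediate
4 | {(2Z)-5-[(2S)-3,3-dimethyloxiran-2-yl]-3-methylpent-2-en-1-yl}trimethylsilane | CC1(C)O[C@H]1CC/C(C)=C\C[Si](C)(C)C | intermediate
5 | pent-4-enal | C=CCCC=O | starting material
6 | (5S)-2-(but-3-en-1-yl)-4,4-dimethyl-5-[(3Z)-3-methyl-5-(trimethylsilyl)pent-3-en-1-yl]-1,3-dioxolane (both C2 epimers; not isolated) | C=CCCC1OC(C)(C)[C@H](CC/C(C)=C\C[Si](C)(C)C)O1 | intermediate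
7 | {[(3S,6S,7S)-7-(but-3-en-1-yl)-6-ethenyl-2,2,6-trimethyloxepan-3-yl]oxy}trimethylsilane (not isolated) | C=CCC[C@@H]1OC(C)(C)[C@@H](O[Si](C)(C)C)CC[C@@]1(C)C=C | intermediate
8 | (3S,6S,7S)-7-(but-3-en-1-yl)-6-ethenyl-2,2,6-trimethyloxepan-3-ol | C=CCC[C@@H]1OC(C)(C)[C@@H](O)CC[C@@]1(C)C=C | intermediate
9 | 4-[(2S,3S,6S)-3-ethenyl-6-hydroxy-3,7,7-trimethyloxepan-2-yl]butan-2-one | CC(=O)CC[C@@H]1OC(C)(C)[C@@H](O)CC[C@@]1(C)C=C | intermediate
10 | 2-[(2S,3S,6S)-6-hydroxy-3,7,7-trimethyl-2-(3-oxobutyl)oxepan-3-yl]acetaldehyde | CC(=O)CC[C@@H]1OC(C)(C)[C@@H](O)CC[C@@]1(C)CC=O | intermediate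
11 | (3S,5aS,6S,7R,9aS)-3,7-dihydroxy-2,2,5a,7-tetramethyldecahydro-1-benzoxepine-6-carbaldehyde | O=C[C@H]1[C@]2(C)CC[C@H](O)C(C)(C)O[C@H]2CC[C@@]1(C)O | intermediate
12 | (3S,5aS,6R,7R,9aS)-6-(hydroxymethyl)-2,2,5a,7-tetramethyldecahydro-1-benzoxepine-3,7-diol | OC[C@H]1[C@]2(C)CC[C@H](O)C(C)(C)O[C@H]2CC[C@@]1(C)O | intermediate
13 | (3S,5aS,6S,7R,9aS)-6-(iodomethyl)-2,2,5a,7-tetramethyldecahydro-1-benzoxepine-3,7-diol | IC[C@H]1[C@]2(C)CC[C@H](O)C(C)(C)O[C@H]2CC[C@@]1(C)O | intermediate
14 | (5aS,6S,7R,9aS)-7-hydroxy-6-(iodomethyl)-2,2,5a,7-tetramethyloctahydro-1-benzoxepin-3(2H)-one | IC[C@H]1[C@]2(C)CCC(=O)C(C)(C)O[C@H]2CC[C@@]1(C)O | intermediate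
15 | 4-[(2S,3S,6S)-6-{[tert-butyl(dimethyl)silyl]oxy}-3-ethenyl-3,7,7-trimethyloxepan-2-yl]butan-2-one | CC(=O)CC[C@@H]1OC(C)(C)[C@@H](O[Si](C)(C)C(C)(C)C)CC[C@@]1(C)C=C | intermediate
16 | 4-[(2S,3S,6S)-6-{[tert-butyl(dimethyl)silyl]oxy}-3-ethenyl-3,7,7-trimethyloxepan-2-yl]but-1-en-2-yl trifluoromethanesulfonate | C=C(OS(=O)(=O)C(F)(F)F)CC[C@@H]1OC(C)(C)[C@@H](O[Si](C)(C)C(C)(C)C)CC[C@@]1(C)C=C | intermediate
17 | 4-[(2S,3S,6S)-6-{[tert-butyl(dimethyl)silyl]oxy}-3,7,7-trimethyl-3-(2-oxoethyl)oxepan-2-yl]but-1-en-2-yl trifluoromethanesulfonate | C=C(OS(=O)(=O)C(F)(F)F)CC[C@@H]1OC(C)(C)[C@@H](O[Si](C)(C)C(C)(C)C)CC[C@@]1(C)CC=O | intermediate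
18 | (3S,5aS,6R,9aS)-3-{[tert-butyl(dimethyl)silyl]oxy}-2,2,5a-trimethyl-7-methylidenedecahydro-1-benzoxepine-6-carbaldehyde | C=C1CC[C@@H]2OC(C)(C)[C@@H](O[Si](C)(C)C(C)(C)C)CC[C@@]2(C)[C@@H]1C=O | intermediate
19 | coupled hydroxy ketone (name as in step 15; both carbinol epimers) | C=C1CC[C@@H]2OC(C)(C)[C@@H](O[Si](C)(C)C(C)(C)C)CC[C@@]2(C)[C@@H]1C(O)C[C@H]1[C@]2(C)CCC(=O)C(C)(C)O[C@H]2CC[C@@]1(C)O | intermediate
20 | O-phenyl thionocarbonate of 19 (name as in step 16; both epimers) | C=C1CC[C@@H]2OC(C)(C)[C@@H](O[Si](C)(C)C(C)(C)C)CC[C@@]2(C)[C@@H]1C(OC(=S)Oc1ccccc1)C[C@H]1[C@]2(C)CCC(=O)C(C)(C)O[C@H]2CC[C@@]1(C)O | intermediate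
21 | (5aS,6S,7R,9aS)-6-{2-[(3S,5aS,6R,9aS)-3-{[tert-butyl(dimethyl)silyl]oxy}-2,2,5a-trimethyl-7-methylidenedecahydro-1-benzoxepin-6-yl]ethyl}-7-hydroxy-2,2,5a,7-tetramethyloctahydro-1-benzoxepin-3(2H)-one | C=C1CC[C@@H]2OC(C)(C)[C@@H](O[Si](C)(C)C(C)(C)C)CC[C@@]2(C)[C@@H]1CC[C@H]1[C@]2(C)CCC(=O)C(C)(C)O[C@H]2CC[C@@]1(C)O | intermediate
22 | (5aS,6S,7R,9aS)-6-{2-[(3S,5aS,6R,9aS)-3-{[tert-butyl(dimethyl)silyl]oxy}-2,2,5a-trimethyl-7-methylidenedecahydro-1-benzoxepin-6-yl]ethyl}-2,2,5a,7-tetramethyl-3-oxodecahydro-1-benzoxepin-7-yl acetate | C=C1CC[C@@H]2OC(C)(C)[C@@H](O[Si](C)(C)C(C)(C)C)CC[C@@]2(C)[C@@H]1CC[C@H]1[C@]2(C)CCC(=O)C(C)(C)O[C@H]2CC[C@@]1(C)OC(C)=O | intermediate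
23 | (5aS,6S,7R,9aS)-6-{2-[(3S,5aS,6R,9aS)-3-hydroxy-2,2,5a-trimethyl-7-methylidenedecahydro-1-benzoxepin-6-yl]ethyl}-2,2,5a,7-tetramethyl-3-oxodecahydro-1-benzoxepin-7-yl acetate (CNP0148623.1) | C=C1CC[C@@H]2OC(C)(C)[C@@H](O)CC[C@@]2(C)[C@@H]1CC[C@H]1[C@]2(C)CCC(=O)C(C)(C)O[C@H]2CC[C@@]1(C)OC(C)=O | target

**Step count and risks**

Total step count: 19. Longest linear sequence: 15 steps (steps 1–10, then 15–19).

Step 4 (key step, proposed new method). What may go wrong: the allylsilane may cyclise onto the activated epoxide before the aldehyde is captured; the ring may close through the secondary oxygen to a six-membered ether; the transfer of chirality from C3 to C6 and C7 may be incomplete. Fallback with known chemistry only, setting out from 3 and coming back at 8: acid-catalysed hydration of the epoxide (HClO4, THF/H2O, 0 °C) should give methyl (2Z,6S)-6,7-dihydroxy-3,7-dimethyloct-2-en-1-yl carbonate F1. Acetalisation with 5 (pyridinium p-toluenesulfonate, MgSO4, CH2Cl2) gives methyl (2Z)-5-[(4S)-2-(but-3-en-1-yl)-5,5-dimethyl-1,3-dioxolan-4-yl]-3-methylpent-2-en-1-yl carbonate F2. Palladium-catalysed silylation as in step 3 then delivers 6 as an isolated compound, and its acetal–allylsilane cyclisation with Me3SiOTf followed by methanolysis of 7 leads to 8. The epoxide and the allylsilane then never meet a Lewis acid together, at the price of three extra steps.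

Step 14. What may go wrong: base-induced migration of the new β,γ-double bond into conjugation with the aldehyde, aldol self-condensation, or addition of the alkenylpalladium species to the carbonyl group instead of enolate coupling. Fallback, setting out from 17 and coming back at 18: silylation of the aldehyde (t-BuMe2SiOTf, Et3N, CH2Cl2) to 4-[(2S,3S,6S)-6-{[tert-butyl(dimethyl)silyl]oxy}-3-(2-{[tert-butyl(dimethyl)silyl]oxy}ethenyl)-3,7,7-trimethyloxepan-2-yl]but-1-en-2-yl trifluoromethanesulfonate F3. Elimination of the enol triflate with LiN(i-Pr)2 (THF, −78 °C) gives the terminal alkyne tert-butyl({2-[(2S,3S,6S)-2-(but-3-yn-1-yl)-6-{[tert-butyl(dimethyl)silyl]oxy}-3,7,7-trimethyloxepan-3-yl]ethenyl}oxy)dimethylsilane F4. A Conia-ene-type 6-exo-dig carbocyclisation of the silyl enol ether onto the alkyne, catalysed by monovalent gold (Ph3PAuCl/AgBF4, CH2Cl2/MeOH, rt), then gives 18 under neutral conditions.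

Step 15. What may go wrong: slow formation or protonation of the β-branched alkylchromium species by the free hydroxyl group, and epimerisation or double-bond migration of the sensitive aldehyde during a slow addition. Fallback, setting out from 18 and 14 and coming back at 21 (steps 16 and 17 are then not needed): NaBH4 reduction of 18 to [(3S,5aS,6R,9aS)-3-{[tert-butyl(dimethyl)silyl]oxy}-2,2,5a-trimethyl-7-methylidenedecahydro-1-benzoxepin-6-yl]methanol F5. Iodination (I2, PPh3, imidazole) gives tert-butyl{[(3S,5aS,6R,9aS)-6-(iodomethyl)-2,2,5a-trimethyl-7-methylidenedecahydro-1-benzoxepin-3-yl]oxy}dimethylsilane F6. Zinc insertion (Zn dust, N,N-dimethylacetamide) gives iodido{[(3S,5aS,6R,9aS)-3-{[tert-butyl(dimethyl)silyl]oxy}-2,2,5a-trimethyl-7-methylidenedecahydro-1-benzoxepin-6-yl]methyl}zinc F7. Nickel-catalysed alkyl–alkyl Negishi coupling of F7 with 14 (Ni(cod)2, bis(1,5-cyclooctadiene)nickel, with 2,6-bis[(4S)-4-sec-butyl-4,5-dihydrooxazol-2-yl]pyridine, rt) then forms the C12–C13 bond directly.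

**Further compounds**

F1 | step 4 | methyl (2Z,6S)-6,7-dihydroxy-3,7-dimethyloct-2-en-1-yl carbonate | CC(C)(O)[C@@H](O)CC/C(C)=C\COC(=O)OC
F2 | step 4 | methyl (2Z)-5-[(4S)-2-(but-3-en-1-yl)-5,5-dimethyl-1,3-dioxolan-4-yl]-3-methylpent-2-en-1-yl carbonate | C=CCCC1OC(C)(C)[C@H](CC/C(C)=C\COC(=O)OC)O1
F3 | step 14 | 4-[(2S,3S,6S)-6-{[tert-butyl(dimethyl)silyl]oxy}-3-(2-{[tert-butyl(dimethyl)silyl]oxy}ethenyl)-3,7,7-trimethyloxepan-2-yl]but-1-en-2-yl trifluoromethanesulfonate | C=C(OS(=O)(=O)C(F)(F)F)CC[C@@H]1OC(C)(C)[C@@H](O[Si](C)(C)C(C)(C)C)CC[C@@]1(C)C=CO[Si](C)(C)C(C)(C)C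
F4 | step 14 | tert-butyl({2-[(2S,3S,6S)-2-(but-3-yn-1-yl)-6-{[tert-butyl(dimethyl)silyl]oxy}-3,7,7-trimethyloxepan-3-yl]ethenyl}oxy)dimethylsilane | C#CCC[C@@H]1OC(C)(C)[C@@H](O[Si](C)(C)C(C)(C)C)CC[C@@]1(C)C=CO[Si](C)(C)C(C)(C)C
F5 | step 15 | [(3S,5aS,6R,9aS)-3-{[tert-butyl(dimethyl)silyl]oxy}-2,2,5a-trimethyl-7-methylidenedecahydro-1-benzoxepin-6-yl]methanol | C=C1CC[C@@H]2OC(C)(C)[C@@H](O[Si](C)(C)C(C)(C)C)CC[C@@]2(C)[C@@H]1CO
F6 | step 15 | tert-butyl{[(3S,5aS,6R,9aS)-6-(iodomethyl)-2,2,5a-trimethyl-7-methylidenedecahydro-1-benzoxepin-3-yl]oxy}dimethylsilane | C=C1CC[C@@H]2OC(C)(C)[C@@H](O[Si](C)(C)C(C)(C)C)CC[C@@]2(C)[C@@H]1CI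
F7 | step 15 | iodido{[(3S,5aS,6R,9aS)-3-{[tert-butyl(dimethyl)silyl]oxy}-2,2,5a-trimethyl-7-methylidenedecahydro-1-benzoxepin-6-yl]methyl}zinc | C=C1CC[C@@H]2OC(C)(C)[C@@H](O[Si](C)(C)C(C)(C)C)CC[C@@]2(C)[C@@H]1C[Zn]I
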